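**Plan**
- Retrosynthesis: the C5 ester and the silyl and enol-ether masks are removed first. The γ-lactone is then cut at O–C6 and at C11–C12 in one stroke, which takes out CO2 and leaves a C5–C6 β-epoxide next to a C11 enol triflate. Next come epoxide → C5=C6, the C1–C2 cut (ketone + acetylide), and removal of one ring carbon (C5) back to (R)-carvone.
- Enabling feature: on the cycloheptane, the lactone O at C6 is trans to the ester O at C5 and cis to C11 at C7. This is the outcome of a 5-exo opening of a C5–C6 epoxide by a carboxylate that hangs from C7 on the opposite face, so C12 and both lactone oxygens can be CO2.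
- Forward ring order: cyclohexenone → cycloheptenone (dibromocarbene expansion) → temporary 8-oxabicyclo[3.2.1]octane (C9–O–C6 bromo ether, masks C5=C6 and C9–OH) → side chain at C1 → bridge removed with zinc → epoxide → second temporary ring (C9–O–C2 enol ether, stores the C2 ketone) → γ-lactone → ester → release.
- Stereochemistry: C7 comes from carvone and C9 from anti conjugate borylation. C10 and C1 come from the rigid oxa-bridged chair, and C5/C6 from the β-epoxide and its inversion at C6. C4 and C2' come from (S)-but-3-yn-2-ol and (S)-2-methylbutanoic anhydride.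

Key step: step 11

Numbering and faces:
- C1 is the carbinol carbon bearing the chain C2(=O)–C3–C4(OH)–C15.
- C5 = CH–O-ester, C6 = CH–O-lactone, C7 = CH–C11, C8 = CH2, C9 = CHOH, C10 = CH–CH3 (C14).
- C11=C13H2, and C12 is the lactone C=O.
- The β face carries H6, H7, O–C5, O–C9 and C2. The α face carries O–C6, C11, C14 and O–C1.

Assumption: 23 rests as the open C2 ketone that is drawn, not as its bridged C2/C9–O hemiketal 22.

Step 1
Reactants: 1 (R)-carvone
Product: 3 (3R,5R)-3-hydroxy-2-methyl-5-(prop-1-en-2-yl)cyclohexan-1-one (C10 epimers), via boryl ketone 2 (not isolated)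
Conditions: B2pin2, CuCl (cat.), DPEphos (cat.), NaOtBu (cat.), MeOH, THF, rt; then NaBO3·4H2O, THF/H2O, rt
Reagents that add atoms: sodium perborate [Na+].[Na+].O[B-]1(O)OO[B-](O)(O)OO1; bis(pinacolato)diboron CC1(C)OB(OC1(C)C)B1OC(C)(C)C(C)(C)O1 (its boron stays only in 2)
Why: Copper-catalysed conjugate borylation followed by C–B oxidation is a standard β-hydroxylation of enones; as in cuprate additions to carvone the boryl-copper adds axially to C9 anti to the C7 isopropenyl group, the oxidation keeps that configuration (β C9–O), the unactivated isopropenyl alkene is not touched, and the C10 epimer mixture is corrected in step 3.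

Step 2
Reactants: 3 β-hydroxy ketone
Product: 4 C9–OTMS ether / C1=C6 trimethylsilyl enol ether
Conditions: TMSCl, LDA, THF, −78 °C (internal quench)
Reagents that add atoms: chlorotrimethylsilane C[Si](C)(C)Cl
Why: Kinetic deprotonation by LDA takes the unhindered C6 methylene rather than the tertiary C10–H, so the enol ether forms away from the β-oxygen (no elimination) and the C9 alkoxide is capped in the same operation.

Step 3
Reactants: 4 bis-silyl compound
Product: 7 bromo oxa-bridged ketone (4-bromo-2-methyl-6-isopropenyl-8-oxabicyclo[3.2.1]octan-3-one), via dibromocyclopropane 5 (not isolated), via hydroxy bromoenone 6 (not isolated)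
Conditions: CHBr3, KOtBu, pentane, −25 to 0 °C; then 1 M aq HCl, THF, 40 °C
Reagents that add atoms: bromoform BrC(Br)Br
Why: Dihalocarbene ring expansion of a silyl enol ether followed by oxa-Michael closure: the electrophilic carbene picks the most electron-rich alkene, the siloxy-dibromocyclopropane opens on desilylation with loss of bromide to the 2-bromoenone whose new carbon is C5, the freed β C9–OH adds 5-exo-trig to C6 (possible only on the β face, anti to C11), the bromo-enol is protonated on the open exo face so that Br ends equatorial (α), and acid enolisation, which runs away from the halogen towards C10, equilibrates the methyl group to the equatorial α position of the rigid pyranone chair.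

Step 4
Reactants: 8 (S)-but-3-yn-2-ol
Product: 9 (S)-3-(tert-butyldimethylsilyloxy)but-1-yne
Conditions: TBSCl, imidazole, CH2Cl2, rt
Reagents that add atoms: tert-butyldimethylsilyl chloride CC(C)(C)[Si](C)(C)Cl
Why: Standard O-silylation that does not touch the carbinol centre, which becomes C4 (S) of the target.

Step 5
Reactants: 7 bromo oxa-bridged ketone; 9 silyloxy alkyne
Product: 11 C1 β-alkynyl α-OTES bromo ether, via bromohydrin 10 (not isolated)
Conditions: 9, n-BuLi, THF, −78 °C; LaCl3·2LiCl (cat.); 7, −78 °C; then TESOTf, −78 to −20 °C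
Reagents that add atoms: triethylsilyl trifluoromethanesulfonate CC[Si](CC)(CC)OS(=O)(=O)C(F)(F)F
Why: 1,2-Addition of a lanthanide-activated lithium acetylide to a ketone: in the 8-oxabicyclo[3.2.1]octan-3-one chair the endo (α) face of C1 is closed by the C7–C8 bridge and its endo isopropenyl group, so the acetylide enters along the equatorial β trajectory and the oxygen becomes axial (α), the equatorial bromine lies near the carbonyl plane and gives no bias, and immediate silylation of the alkoxide blocks semipinacol migration.

Step 6
Reactants: 11 isopropenyl bromo ether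
Product: 13 C7 endo-acetyl bromo ether, via ozonide 12 (not isolated)
Conditions: O3, CH2Cl2, −78 °C (dye indicator); then Me2S, −78 °C to rt
Reagents that add atoms: ozone [O-][O+]=O
Why: Ozonolysis with reductive work-up cleaves the isopropenyl group, the only alkene present because C5=C6 is masked in the bromo ether, while the hindered internal alkyne reacts far more slowly with ozone.

Step 7
Reactants: 13 methyl ketone
Product: 14 C11 enol triflate (1-(triflyloxy)vinyl group at C7)
Conditions: KHMDS, THF, −78 °C; PhNTf2, −78 to 0 °C
Reagents that add atoms: N-phenylbis(trifluoromethanesulfonimide) O=S(=O)(N(c1ccccc1)S(=O)(=O)C(F)(F)F)C(F)(F)F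
Why: Kinetic enolisation of a methyl ketone at the methyl group by a bulky amide base and O-triflation gives the terminal enol triflate, whereas the tertiary C7–H, whose removal would eject the bridge oxygen by E1cB, is kinetically much less acidic, so that C7 keeps its configuration.

Step 8
Reactants: 14 bromo ether enol triflate
Product: 15 cyclohept-5-ene with free β C9–OH
Conditions: activated Zn dust, THF/EtOH, 60 °C; aq NH4Cl work-up
Reagents that add atoms: none
Why: Boord-type (Vasella-like) reductive fragmentation of a β-bromo ether: the C5–Br bond is anti-periplanar only to the C6–O bridge bond and gauche to the C1–OTES bond, so the bridge oxygen leaves, the endo crowding is released, C5=C6 and the C9–OH reappear, and enol triflate, alkyne and silyl ethers are inert to zinc.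

Step 9
Reactants: 15 cycloheptenol
Product: 16 C5–C6 β-epoxide
Conditions: mCPBA, NaHCO3, CH2Cl2, 0 °C
Reagents that add atoms: 3-chloroperbenzoic acid O=C(OO)c1cccc(Cl)c1
Why: Peracid epoxidation under combined hydroxyl direction and steric control: the C9–OH that has just left C6 sits over the β face and hydrogen-bonds the peracid, the α face is covered by the C1–OTES group and the C7 side chain, and the electron-poor enol triflate and the alkyne do not compete.

Step 10
Reactants: 16 epoxy alkynol
Product: 17 bridged (Z)-enol ether (C9–O–C2, 7-oxabicyclo[4.2.1]nonane type)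
Conditions: AuCl (cat.), K2CO3 (cat.), MeCN, rt
Reagents that add atoms: none
Why: Gold(I)-catalysed 5-exo-dig hydroalkoxylation of a 4-alkyn-1-ol: the β C9–OH and the β alkynyl group at C1 are 1,3-cis, so anti oxyauration at C2 and protodeauration give the (Z)-alkylidene oxolane, which fixes the future ketone at C2 rather than C3 and protects C9–OH in one temporary ring, while the basic medium spares epoxide, triflate and silyl ethers.

Step 11
Reactants: 17 epoxy enol triflate
Product: 19 cis-fused α-methylene-γ-butyrolactone with free β C5–OH, via magnesium epoxy-acrylate 18 (not isolated)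
Conditions: CO2 (1 atm), PdCl2(PPh3)2 (cat.), n-Bu4NBF4, DMF, undivided cell, carbon-felt cathode, Mg anode, −2.0 V vs SCE, 20 °C; then 40 °C; pH 7 buffer
Reagents that add atoms: carbon dioxide O=C=O
Why: Proposed new method: Pd(0) inserts into the C11–OTf bond, the vinylpalladium(II) cation takes up two electrons at the cathode and the resulting nucleophilic vinyl species attacks CO2 (C11–C12 bond), after which the carboxylate 18, paired with the Mg2+ set free at the anode that also coordinates the oxirane oxygen, opens the C6–O bond from the rear (O–C6 bond). The closest known reaction types are the palladium-catalysed electrocarboxylation of enol triflates to 2-substituted acrylic acids with a sacrificial magnesium anode and the ready lactonisation of γ,δ-epoxy carboxylates; what is new is their merger on a triflate that carries the epoxide, so that CO2 is built in as a whole lactone unit. The one ring that closes, the γ-lactone O–C12–C11–C7–C6, forms in the 5-exo-tet mode, while 6-endo attack at C5 is disfavoured by the trajectory and by the neopentyl position next to quaternary C1. C6 is the only centre that changes: it is inverted from β-O to α-O because C7 holds the carboxylate on the α face, anti to the β-epoxide, which enforces the cis ring fusion, and C5 keeps its β oxygen, now the only free hydroxyl. The step needs chemoselective reduction and an epoxide that stays silent until the carboxylate exists: only the C–OTf bond reacts with Pd(0) at this potential, the isolated epoxide, enol ether and silyl ethers are not reduced, the electrolyte offers no nucleophilic halide, C1–O is silylated (no Payne shift) and C9–O is tied up in the enol ether (no proton source).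

Step 12
Reactants: 19 hydroxy lactone; 20 (S)-2-methylbutanoic anhydride
Product: 21 C5 (S)-2-methylbutanoate
Conditions: 20, DMAP, Et3N, CH2Cl2, rt
Reagents that add atoms: none
Why: DMAP-catalysed acylation with the enantiopure anhydride esterifies the only free hydroxyl under basic conditions that spare the acid-labile enol ether and avoid a ketene pathway, so that the 2'S centre is not scrambled.

Step 13
Reactants: 21 protected ester
Product: 23 target CNP0291806.1, via bridged hemiketal 22 (not isolated)
Conditions: 48% aq HF, MeCN, 0 °C to rt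
Reagents that add atoms: water O
Why: Aqueous HF cleaves the TES and TBS ethers and protonates the enol ether at C3, water adds to the oxocarbenium ion at C2 and the bridged hemiketal opens to the C2 ketone and the C9–OH, no stereocentre is touched, and the α-methylene lactone and the ester tolerate the mild acid.

**Compound list**
1 | (R)-(−)-carvone, (5R)-2-methyl-5-(prop-1-en-2-yl)cyclohex-2-en-1-one | CC1=CC[C@H](CC1=O)C(C)=C | starting material
2 | (3R,5R)-2-methyl-3-(pinacolatoboryl)-5-(prop-1-en-2-yl)cyclohexan-1-one, C2 (= C10) epimers | O=C1C[C@H](C(C)=C)C[C@@H](B2OC(C)(C)C(C)(C)O2)C1C | intermediate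
3 | (3R,5R)-3-hydroxy-2-methyl-5-(prop-1-en-2-yl)cyclohexan-1-one, C2 (= C10) epimers | O=C1C[C@H](C(C)=C)C[C@@H](O)C1C | intermediate
4 | bis-TMS derivative of 3: C9–OTMS ether and C1=C6 trimethylsilyl enol ether | C[Si](C)(C)OC1=C[C@H](C(C)=C)C[C@@H](O[Si](C)(C)C)C1C | intermediate
5 | 7,7-dibromo-1-(trimethylsilyloxy)bicyclo[4.1.0]heptane from 4 (CBr2 across C1=C6, new fusion centres not defined) | C[Si](C)(C)OC12C(Br)(Br)C1[C@H](C(C)=C)C[C@@H](O[Si](C)(C)C)C2C | intermediate
6 | (4R,6R)-2-bromo-6-hydroxy-7-methyl-4-(prop-1-en-2-yl)cyclohept-2-en-1-one, C7 (= C10) epimers | O=C1C(Br)=C[C@H](C(C)=C)C[C@@H](O)C1C | intermediate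
7 | 4-bromo-2-methyl-6-(prop-1-en-2-yl)-8-oxabicyclo[3.2.1]octan-3-one; C9–O–C6 bridge on the β face, 2-Me (C10) and 4-Br (C5) equatorial (α), 6-isopropenyl (C7) endo (α) | O=C1[C@H](Br)[C@H]2O[C@H](C[C@H]2C(C)=C)[C@@H]1C | intermediate
8 | (S)-but-3-yn-2-ol | C#C[C@H](C)O | starting material
9 | (S)-3-(tert-butyldimethylsilyloxy)but-1-yne | C#C[C@H](C)O[Si](C)(C)C(C)(C)C | intermediate
10 | adduct of 7 and 9: C1 carbinol (present as lithium alkoxide) with axial α-OH and equatorial β-alkynyl group, other centres as in 7 | O[C@]1(C#C[C@H](C)O[Si](C)(C)C(C)(C)C)[C@H](Br)[C@H]2O[C@H](C[C@H]2C(C)=C)[C@@H]1C | intermediate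
11 | C1–OTES ether of 10 | CC[Si](CC)(CC)O[C@]1(C#C[C@H](C)O[Si](C)(C)C(C)(C)C)[C@H](Br)[C@H]2O[C@H](C[C@H]2C(C)=C)[C@@H]1C | intermediate
12 | secondary ozonide (3-methyl-1,2,4-trioxolan-3-yl group at C7) of 11 | CC[Si](CC)(CC)O[C@]1(C#C[C@H](C)O[Si](C)(C)C(C)(C)C)[C@H](Br)[C@H]2O[C@H](C[C@H]2C3(C)OCOO3)[C@@H]1C | intermediate
13 | C7 endo-acetyl analogue of 11 | CC[Si](CC)(CC)O[C@]1(C#C[C@H](C)O[Si](C)(C)C(C)(C)C)[C@H](Br)[C@H]2O[C@H](C[C@H]2C(C)=O)[C@@H]1C | intermediate
14 | C7 endo-[1-(trifluoromethylsulfonyloxy)vinyl] analogue of 11 | CC[Si](CC)(CC)O[C@]1(C#C[C@H](C)O[Si](C)(C)C(C)(C)C)[C@H](Br)[C@H]2O[C@H](C[C@H]2C(=C)OS(=O)(=O)C(F)(F)F)[C@@H]1C | intermediate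
15 | cycloheptene (C5=C6) with α C1–OTES, β C1-alkynyl, α C10–Me, β C9–OH, α C7 enol-triflate side chain | C=C(OS(=O)(=O)C(F)(F)F)[C@H]1C=C[C@](O[Si](CC)(CC)CC)(C#C[C@H](C)O[Si](C)(C)C(C)(C)C)[C@@H](C)[C@H](O)C1 | intermediate
16 | C5–C6 β-epoxide of 15 | C=C(OS(=O)(=O)C(F)(F)F)[C@H]1[C@@H]2O[C@@H]2[C@](O[Si](CC)(CC)CC)(C#C[C@H](C)O[Si](C)(C)C(C)(C)C)[C@@H](C)[C@H](O)C1 | intermediate
17 | bridged (Z)-enol ether from 16: C9–O–C2(=C3H–C4), β bridge, epoxide and triflate unchanged | C=C(OS(=O)(=O)C(F)(F)F)[C@H]1[C@@H]2O[C@@H]2[C@]3(O[Si](CC)(CC)CC)/C(=C/[C@H](C)O[Si](C)(C)C(C)(C)C)O[C@H](C1)[C@@H]3C | intermediate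
18 | 2-substituted acrylic acid (C11–CO2H, present as magnesium carboxylate) with intact β-epoxide | C=C(C(=O)O)[C@H]1[C@@H]2O[C@@H]2[C@]3(O[Si](CC)(CC)CC)/C(=C/[C@H](C)O[Si](C)(C)C(C)(C)C)O[C@H](C1)[C@@H]3C | intermediate
19 | cis-fused α-methylene-γ-butyrolactone (α O–C6, α C11) with free β C5–OH, masks as in 17 | C=C1C(=O)O[C@@H]2[C@H]1C[C@H]3O/C(=C\[C@H](C)O[Si](C)(C)C(C)(C)C)[C@@](O[Si](CC)(CC)CC)([C@H]2O)[C@H]3C | intermediate
20 | (S)-2-methylbutanoic anhydride | CC[C@H](C)C(=O)OC(=O)[C@@H](C)CC | starting material
21 | C5 (S)-2-methylbutanoate of 19 | C=C1C(=O)O[C@@H]2[C@H]1C[C@H]3O/C(=C\[C@H](C)O[Si](C)(C)C(C)(C)C)[C@@](O[Si](CC)(CC)CC)([C@H]2OC(=O)[C@@H](C)CC)[C@H]3C | intermediate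
22 | desilylated bridged C2 hemiketal (C9–O–C2(OH), C2 not defined) | C=C1C(=O)O[C@@H]2[C@H]1C[C@H]3OC(O)(C[C@H](C)O)[C@@](O)([C@H]2OC(=O)[C@@H](C)CC)[C@H]3C | intermediate
23 | CNP0291806.1 | C=C1C(=O)O[C@@H]2[C@H]1C[C@@H](O)[C@H](C)[C@@](O)(C(=O)C[C@H](C)O)[C@H]2OC(=O)[C@@H](C)CC | target

Total step count: 13. Longest linear sequence: 12 (steps 1–3 and 5–13).

**Steps most likely to fail**

Step 11 (Proposed new method).
- Possible failures: protonation of the reduced vinylpalladium species instead of CO2 capture, a carboxylate that forms but opens the epoxide too slowly, or competing opening at C5.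
- Fallback with known chemistry, setting out from 17: palladium-catalysed methoxycarbonylation of the enol triflate (Pd(PPh3)4, CO, MeOH, Et3N, DMF) should give the methyl 2-substituted acrylate F1.
- Me3SnOH in 1,2-dichloroethane should cleave the ester to the acid 18.
- Warming 18 with Cs2CO3 in DMF should close the lactone by the same 5-exo opening, and the route is rejoined at 19.

Step 5.
- Possible failures: slow addition at the hindered carbonyl, which lets enolisation or bromine abstraction by the acetylide take over, and incomplete silylation of the crowded axial alkoxide.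
- Fallback, setting out from 7, builds the chain in two stages. The smaller and less basic ethynylmagnesium bromide (LaCl3·2LiCl), followed by TESOTf, should give the ethynyl carbinol silyl ether F2.
- Zinc/chiral amino-alcohol-mediated asymmetric addition of F2 to acetaldehyde, with the ligand enantiomer chosen for the 4S carbinol, should give the propargylic alcohol F3.
- TBSCl/imidazole brings the sequence back at 11.

Step 8.
- Possible failures: sluggish zinc insertion into the hindered secondary bromide, simple hydrodebromination, or loss of the C1 silyloxy group instead of the bridge oxygen.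
- Fallback, setting out from 14, replaces the carbanion-type elimination by an ionic one under stereoelectronic control.
- TMSCl/NaI in MeCN with 2,6-lutidine silylates the bridge oxygen. The anti-periplanar C5–Br participates to a bromonium ion, and iodide removes the bromine.
- This should give the C9–OTMS ether F4. Brief K2CO3/MeOH treatment frees C9–OH and the route is rejoined at 15.

**Further compounds**
F1 | step 11 | methyl 2-substituted acrylate (C11–CO2Me) with intact β-epoxide and masks of 17 | C=C(C(=O)OC)[C@H]1[C@@H]2O[C@@H]2[C@]3(O[Si](CC)(CC)CC)/C(=C/[C@H](C)O[Si](C)(C)C(C)(C)C)O[C@H](C1)[C@@H]3C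
F2 | step 5 | C1 β-ethynyl α-OTES bromo ether | CC[Si](CC)(CC)O[C@]1(C#C)[C@H](Br)[C@H]2O[C@H](C[C@H]2C(C)=C)[C@@H]1C
F3 | step 5 | (4S)-propargylic alcohol, O-desilyl (C4–OH) analogue of 11 | CC[Si](CC)(CC)O[C@]1(C#C[C@H](C)O)[C@H](Br)[C@H]2O[C@H](C[C@H]2C(C)=C)[C@@H]1C
F4 | step 8 | C9–OTMS ether of 15 | C=C(OS(=O)(=O)C(F)(F)F)[C@H]1C=C[C@](O[Si](CC)(CC)CC)(C#C[C@H](C)O[Si](C)(C)C(C)(C)C)[C@@H](C)[C@H](O[Si](C)(C)C)C1
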